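**Compound numbers used throughout:** ring B/D series 1–9, ring A series 10–18, coupled series 19–24 (24 = mollicellin B). Ring B positions are numbered as in chroman (O1, C2, C3, C4, C4a, C5–C8, C8a); ring A positions as in the benzoic acid (C1 bears the carboxyl carbon).

## The problem

Mollicellin B (24) is an achiral tetracyclic depsidone. Ring A (a 3-formyl-4-hydroxy-6-methylbenzoyl unit) and ring B are joined twice: by an aryl ester from the ring A carbonyl to O6 of ring B, and by a diaryl ether from C2 of ring A to O7 of ring B. These two links close the seven-membered ring C, and ring B is also fused to ring D, a 2,2-dimethyldihydropyran-4-one. There is no stereocentre, so the whole difficulty is regiochemical. Ring B keeps a single hydrogen and carries three oxygens (O1, O6, O7) that must each receive its own role; exchanging the roles of O6 and O7 would give an isomeric depsidone. Ring A is pentasubstituted, with the formyl group wedged between the ether oxygen and a phenol. The lactone of ring C is an activated aryl ester, ring A is a salicylaldehyde, and ring D is a β-aryloxy ketone with a tertiary alkyl aryl ether, so strong base, strong nucleophiles and hot acid are excluded late in the route. The enabling feature is that O1 and C4 of ring D sit on adjacent ring B carbons (C8a and C4a) and C2 is a dimethyl-substituted carbon without stereochemistry. The bonds O1–C2 and C3–C4 are therefore exactly those formed when an ortho-quinone methide of ring B adds isobutene, and C4, ortho and para to ring oxygens, can be oxidised to the ketone afterwards.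

## Retrosynthesis

**24 from 23.** The last cut is the O–CH3 bond of the ring A methyl ether 23. A methoxy group ortho to a formyl group is cleaved by BCl3 through a chelate, so no other ether of 23 should be touched. Methyl is the smallest group that keeps the ring A oxygen neutral during the base-mediated ring closure.

**23 from 22.** Ring C is opened at the diaryl ether bond between O7 and C2 of ring A, giving the fluoro ester 22. Closing the ether last is preferred over closing the lactone last for two reasons. The fluorine of 22 lies between a formyl group and the ester carbonyl and is strongly activated for substitution. The nucleophile O7 is para to the C4 ketone and is the most acidic oxygen of the molecule, so the ester already sits on the less acidic oxygen O6 and has little reason to migrate. The forward step asks for a seven-membered ring closure by carbonate.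

**22 from 21 and 19.** The benzyl ether on O7 of 21 is removed by hydrogenolysis, and the C4 carbonyl of 21 is traced to the methylene of chroman ester 19. The oxidation is placed before O7 is freed because DDQ would attack a free phenol, and because the ketone is what makes O7 more acidic than O6. C4 is the only benzylic position ortho and para to ether oxygens; the C5 methyl group is meta to both.

**19 from 9 and 17.** The ester bond is cut to give two fragments of similar size: phenol 9 (rings B and D, O7 benzylated) and acid 17 (ring A, with fluorine as the latent ether site). The forward reaction is acylation of a hindered phenol by a 2,6-disubstituted benzoyl chloride.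

**9 from 7 and 6.** The C6–O bond comes from a C6 aldehyde 7 by Baeyer–Villiger oxidation, and 7 from chroman 6 by formylation. This is done at the chroman stage because the ring is still electron-rich there and the site is well defined: C6 is para to O1 and ortho to the benzyloxy group, whereas C8 lies between two oxygens. After the ketone is in place the ring would be deactivated and the site less certain.

**6 from 3 and 4 (key cut).** Ring D is opened at O1–C2 and C3–C4, giving ortho-hydroxybenzyl alcohol 3 and isobutene 4. The neighbouring cut, annulation of an orcinol with a 3,3-dimethylacryloyl unit, would give the chromanone directly but as a mixture of 5-methyl and 7-methyl isomers. Here the positions of O1 and C4 are fixed by the hydroxyl and hydroxymethyl groups of 3. Two bonds and a ring are traded for an arene and a C4 gas. The forward reaction must generate the quinone methide without acid and let an unactivated alkene capture it before it condenses with itself.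

**3 from 2 and 1.** Alcohol 3 is the reduction product of aldehyde 2, which is the monobenzyl ether of commercial 2,4-dihydroxy-6-methylbenzaldehyde 1. The chelated 2-hydroxyl is left free and becomes O1.

**17 from 14, 12, 11 and 10.** The carboxyl and formyl carbons of 17 are cut off in turn. Bromine para to the methoxy group of 11 marks the carboxyl site (12). Lithiation between fluorine and methoxy places the formyl group (14). The carboxyl is introduced last by bromine–lithium exchange with the aldehyde masked in the flask, because a pre-formed ortho-toluic acid would be metalated at its methyl group. Anisole 11 comes from commercial 3-fluoro-5-methylphenol 10.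

## Roads not taken

**Alternative 1:** Oxidative para C–H lactonisation. The cut is the bond from the ester oxygen to C6 of ring B, made last by C–H oxidation. Diaryl ether acid A2 would be oxidised at its orcinol-type phenol by PhI(OAc)2; the tethered carboxylate adds to the free para carbon and tautomerisation gives depsidone A1.
- Merits: ring B needs no pre-installed C6 oxygen, so steps 4, 5 and 10 of the present plan have no counterpart, and ring C forms in one operation with the aldehyde already in place. To the A–B–C core this road is shorter, which is a real advantage.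
- Weak points: the para carbon is flanked by methyl and aryloxy groups, the ring formed is seven-membered, and capture by acetate or attack at the ortho carbon compete. A1 is a hydroquinone monoester with a free phenol and is more easily oxidised than A2.
- Decisive weakness: ring D is still missing. It would have to be annulated onto A1 with a 3,3-dimethylacryloyl unit in strong acid, in the presence of the lactone and the aldehyde.
- Comparison: the chosen plan spends more steps but builds ring D first, under neutral conditions, where the starting aldehyde fixes its orientation. The finished depsidone then meets only carbonate, hydrogen and BCl3.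

**Alternative 2:** Aryne and ketene acetal (2+2), then ketene-relay lactonisation. The cut removes both carbons that become the methyl and carboxyl groups of ring A. The aryne released from silyl triflate A4 by CsF adds 1,1-dimethoxyethene A5 to give benzocyclobutenone ketal A3. Ketal hydrolysis, debenzylation and thermal opening of the four-membered ring to a ketene, captured by the ring B hydroxyl, would give the lactone and the ortho methyl group at once (A6).
- Merits: the ester to the hindered O6 forms intramolecularly and without an activated acid or base. On this point it is better than steps 10 and 13 here, since neither a hindered coupling nor acyl migration can arise.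
- Weak points: A4 already contains the complete chromanone with O6 and O7 differentiated, so the ring D problem is presupposed, and A4 needs silylation and triflation on top of a diaryl ether synthesis. The aryne regiochemistry rests on the inductive effect of the aryloxy group alone.
- Decisive weakness: A6 lacks the formyl group. It would have to enter late at the carbon between two oxygens, the site electrophiles avoid, while the free carbon next to the methyl group is favoured.
- Comparison: the chosen plan sets the formyl group by directed lithiation where its site is certain, and is considerably shorter.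

**Alternative 3:** Moore cyclobutenone ring expansion builds ring B. Thermolysis of cyclobutenone A8 opens the four-membered ring to a dienylketene, which closes between the ketene carbon and the CH2 terminus and tautomerises to hydroquinone A7.
- Merits: ring B is made with its three oxygens in unambiguous positions. This removes the one place where the chosen plan relies on arene substitution selectivity (step 4), and on that point it is superior.
- Weak points: A8 requires an aryloxycyclobutenedione and an isopropenyl organometallic addition. A7 is an air-sensitive hydroquinone that has neither ring C, nor ring D, nor the formyl group.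
- What remains after the key step: lactonisation, acid-mediated annulation of ring D, and the same misdirected late formylation of ring A as in Alternative 2.
- Comparison: the chosen plan answers the site question of step 4 with the known preference of resorcinol diethers, and in return settles every regiochemical question early with mild late steps.

Key step: step 3

Remark: 24 has no stereocentre; intermediates 15, 16 and 20 are racemic and need no control.

## Route

**Step 1**
Reactants: 1 2,4-dihydroxy-6-methylbenzaldehyde
Product: 2 4-(benzyloxy)-2-hydroxy-6-methylbenzaldehyde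
Conditions: BnBr, NaHCO3, KI (cat.), MeCN, 80 °C
Reagents that add atoms: benzyl bromide, BrCc1ccccc1
Why: Williamson etherification; the 2-hydroxyl is held in a hydrogen bond to the formyl group and is the weaker acid, so bicarbonate ionises and benzylates only the 4-hydroxyl.

**Step 2**
Reactants: 2 4-(benzyloxy)-2-hydroxy-6-methylbenzaldehyde
Product: 3 5-(benzyloxy)-2-(hydroxymethyl)-3-methylphenol
Conditions: NaBH4, THF–MeOH, 0 °C; pH 7 buffer work-up
Reagents that add atoms: none
Why: Hydride reduction of the aryl aldehyde; the electron-rich salicyl alcohol ionises easily, so the work-up is kept neutral and the material is used without storage.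

**Step 3**
Reactants: 3 5-(benzyloxy)-2-(hydroxymethyl)-3-methylphenol; 4 isobutene
Product: 6 7-(benzyloxy)-2,2,5-trimethylchroman, via ortho-quinone methide 5 (not isolated)
Conditions: isobutene (ca. 30 equiv, condensed), PhMe (0.02 M), steel autoclave, 170 °C
Reagents that add atoms: none
Why: On heating, 3 should lose water by a six-centre 1,4-elimination to give ortho-quinone methide 5. This reacts as an electron-poor 1-oxadiene with isobutene in an inverse-demand hetero-Diels–Alder reaction, an asynchronous (4+2) cycloaddition that closes the six-membered ring D by forming O1–C2 and C3–C4 and restores the aromaticity of ring B. The closest known reaction type is the thermal chroman synthesis from salicyl alcohols and alkenes, which extends to unactivated 1,1-disubstituted alkenes in the preparation of tocopherol-type 2,2-dialkylchromans. No stereocentre is formed, since C2 carries two methyl groups. The step needs regioselectivity: the methide carbon is the electrophilic terminus and bonds to the CH2 end of isobutene, so positive charge develops on the tertiary carbon, which the oxygen then takes. It also needs chemoselectivity over self-condensation of 5, which is secured by high dilution, a large excess of the alkene and a neutral medium in which isobutene neither oligomerises nor alkylates the arene. Hydration and dimerisation of 5 are reversible at this temperature while the cycloaddition is not, and the benzyl ether on the para oxygen excludes a para-quinone methide.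

**Step 4**
Reactants: 6 7-(benzyloxy)-2,2,5-trimethylchroman
Product: 7 7-(benzyloxy)-2,2,5-trimethylchroman-6-carbaldehyde
Conditions: POCl3, DMF, 0 to 50 °C; aq. NaOAc
Reagents that add atoms: N,N-dimethylformamide, CN(C)C=O (formyl carbon); water, O (carbonyl oxygen)
Why: Vilsmeier–Haack formylation; C6 is para to O1 and ortho to the benzyloxy group, while the only other free position, C8, lies between two oxygens, the site resorcinol diethers avoid (orcinol dimethyl ether is formylated next to its methyl group in the same way).

**Step 5**
Reactants: 7 7-(benzyloxy)-2,2,5-trimethylchroman-6-carbaldehyde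
Product: 9 7-(benzyloxy)-2,2,5-trimethylchroman-6-ol, via aryl formate 8 (not isolated)
Conditions: mCPBA, CH2Cl2, 0 °C to rt; aq. Na2S2O3/NaHCO3 wash; then K2CO3 (cat.), MeOH, N2, rt
Reagents that add atoms: 3-chloroperoxybenzoic acid, OOC(=O)c1cccc(Cl)c1
Why: Baeyer–Villiger (Dakin-type) oxidation; in the Criegee adduct of this electron-rich aldehyde the aryl group migrates in preference to hydrogen, and mild methanolysis of formate 8 frees O6 while the benzyl ether keeps O7 distinct.

**Step 6**
Reactants: 10 3-fluoro-5-methylphenol
Product: 11 1-fluoro-3-methoxy-5-methylbenzene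
Conditions: MeI, K2CO3, acetone, reflux
Reagents that add atoms: iodomethane, CI
Why: Williamson methylation of the phenol.

**Step 7**
Reactants: 11 1-fluoro-3-methoxy-5-methylbenzene
Product: 12 2-bromo-1-fluoro-5-methoxy-3-methylbenzene
Conditions: NBS, MeCN, 0 °C to rt
Reagents that add atoms: N-bromosuccinimide, O=C1CCC(=O)N1Br
Why: Electrophilic bromination with NBS in acetonitrile is strongly para-selective for anisoles; the carbon para to the methoxy group lies between fluorine and methyl and is the future carboxyl site.

**Step 8**
Reactants: 12 2-bromo-1-fluoro-5-methoxy-3-methylbenzene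
Product: 14 3-bromo-2-fluoro-6-methoxy-4-methylbenzaldehyde, via aryllithium 13 (not isolated)
Conditions: LiN(i-Pr)2, THF, −78 °C; DMF; aq. NH4Cl
Reagents that add atoms: N,N-dimethylformamide, CN(C)C=O
Why: Directed ortho-metalation; the hydrogen between fluorine and methoxy is the most acidic and is removed by the amide base, which does not exchange with the bromide, and DMF formylates 13 at a temperature where loss of LiF is not expected.

**Step 9**
Reactants: 14 3-bromo-2-fluoro-6-methoxy-4-methylbenzaldehyde
Product: 17 2-fluoro-3-formyl-4-methoxy-6-methylbenzoic acid, via lithium amino alkoxide 15 (not isolated), via aryllithium 16 (not isolated)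
Conditions: morpholine, n-BuLi, THF, −78 °C, then 14; n-BuLi, −78 °C; CO2; aq. HCl
Reagents that add atoms: carbon dioxide, O=C=O
Why: In situ protection of the aldehyde as the α-amino alkoxide (Comins procedure), bromine–lithium exchange and carboxylation; acidic work-up releases the aldehyde, and the carboxyl enters last because a pre-formed ortho-toluic acid would be metalated at its methyl group.

**Step 10**
Reactants: 17 2-fluoro-3-formyl-4-methoxy-6-methylbenzoic acid; 9 7-(benzyloxy)-2,2,5-trimethylchroman-6-ol
Product: 19 7-(benzyloxy)-2,2,5-trimethylchroman-6-yl 2-fluoro-3-formyl-4-methoxy-6-methylbenzoate, via acid chloride 18 (not isolated)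
Conditions: (COCl)2, DMF (cat.), CH2Cl2, 0 °C to rt; then 9, Et3N, DMAP (cat.), CH2Cl2, 0 °C to rt
Reagents that add atoms: none
Why: Acid chloride formation and DMAP-catalysed acylation of the hindered phenol; the small ortho fluorine keeps the acyl chloride accessible, and acylation is much faster than any attack of the phenol on the fluoroarene.

**Step 11**
Reactants: 19 7-(benzyloxy)-2,2,5-trimethylchroman-6-yl 2-fluoro-3-formyl-4-methoxy-6-methylbenzoate
Product: 21 7-(benzyloxy)-2,2,5-trimethyl-4-oxochroman-6-yl 2-fluoro-3-formyl-4-methoxy-6-methylbenzoate, via benzylic alcohol 20 (not isolated)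
Conditions: DDQ (2.5 equiv), 1,4-dioxane–H2O (9:1), rt to 50 °C
Reagents that add atoms: water, O
Why: DDQ benzylic oxidation in wet solvent; hydride is abstracted only from C4, whose cation is stabilised by O1 (ortho) and O7 (para), water traps it as alcohol 20 and a second equivalent of DDQ oxidises this to the aryl ketone, while the C5 methyl group, the benzyl ether and ring A are poorer hydride donors.

**Step 12**
Reactants: 21 7-(benzyloxy)-2,2,5-trimethyl-4-oxochroman-6-yl 2-fluoro-3-formyl-4-methoxy-6-methylbenzoate
Product: 22 7-hydroxy-2,2,5-trimethyl-4-oxochroman-6-yl 2-fluoro-3-formyl-4-methoxy-6-methylbenzoate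
Conditions: H2 (1 atm), Pd/C, EtOAc, rt, stopped after one equivalent of H2
Reagents that add atoms: none
Why: Hydrogenolysis of the aryl benzyl ether; the aryl fluoride, the aryl ester and the donor-conjugated chromanone carbonyl are inert, and the ring A aldehyde, flanked by fluorine and methoxy, should be reduced more slowly than the benzyl ether is cleaved.

**Step 13**
Reactants: 22 7-hydroxy-2,2,5-trimethyl-4-oxochroman-6-yl 2-fluoro-3-formyl-4-methoxy-6-methylbenzoate
Product: 23 mollicellin B methyl ether (24 with OCH3 in place of the ring A hydroxyl)
Conditions: K2CO3, DMF (0.01 M), rt to 50 °C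
Reagents that add atoms: none
Why: Intramolecular nucleophilic aromatic substitution; carbonate ionises O7 (para to the C4 ketone) and the phenoxide displaces the fluoride activated by the ortho formyl and ortho ester carbonyl groups, closing ring C, while the doubly ortho-substituted aroyl group already sits on the less acidic O6 and has neither a thermodynamic nor a kinetic reason to migrate.

**Step 14**
Reactants: 23 mollicellin B methyl ether
Product: 24 mollicellin B
Conditions: BCl3, CH2Cl2, −78 to 0 °C; aq. NaHCO3
Reagents that add atoms: none
Why: Chelation-assisted demethylation; BCl3 bridges the formyl oxygen and the adjacent methoxy oxygen and chloride removes the methyl group, while the lactone, the diaryl ether and ring D offer no such chelate and should survive at low temperature.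

## Compound list

1 | 2,4-dihydroxy-6-methylbenzaldehyde | Cc1cc(O)cc(O)c1C=O | starting material
2 | 4-(benzyloxy)-2-hydroxy-6-methylbenzaldehyde | Cc1cc(OCc2ccccc2)cc(O)c1C=O | intermediate
3 | 5-(benzyloxy)-2-(hydroxymethyl)-3-methylphenol | Cc1cc(OCc2ccccc2)cc(O)c1CO | intermediate
4 | isobutene (2-methylprop-1-ene) | CC(C)=C | starting material
5 | 3-(benzyloxy)-5-methyl-6-methylidenecyclohexa-2,4-dien-1-one (ortho-quinone methide) | C=C1C(=O)C=C(OCc2ccccc2)C=C1C | intermediate
6 | 7-(benzyloxy)-2,2,5-trimethylchroman | Cc1cc(OCc2ccccc2)cc2OC(C)(C)CCc12 | intermediate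
7 | 7-(benzyloxy)-2,2,5-trimethylchroman-6-carbaldehyde | Cc1c(C=O)c(OCc2ccccc2)cc2OC(C)(C)CCc12 | intermediate
8 | 7-(benzyloxy)-2,2,5-trimethylchroman-6-yl formate | Cc1c(OC=O)c(OCc2ccccc2)cc2OC(C)(C)CCc12 | intermediate
9 | 7-(benzyloxy)-2,2,5-trimethylchroman-6-ol | Cc1c(O)c(OCc2ccccc2)cc2OC(C)(C)CCc12 | intermediate
10 | 3-fluoro-5-methylphenol | Cc1cc(O)cc(F)c1 | starting material
11 | 1-fluoro-3-methoxy-5-methylbenzene | COc1cc(C)cc(F)c1 | intermediate
12 | 2-bromo-1-fluoro-5-methoxy-3-methylbenzene | COc1cc(C)c(Br)c(F)c1 | intermediate
13 | (3-bromo-2-fluoro-6-methoxy-4-methylphenyl)lithium | [Li]c1c(F)c(Br)c(C)cc1OC | intermediate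
14 | 3-bromo-2-fluoro-6-methoxy-4-methylbenzaldehyde | COc1cc(C)c(Br)c(F)c1C=O | intermediate
15 | lithium (3-bromo-2-fluoro-6-methoxy-4-methylphenyl)(morpholin-4-yl)methanolate (racemic) | [Li]OC(N1CCOCC1)c1c(F)c(Br)c(C)cc1OC | intermediate
16 | lithium (2-fluoro-3-lithio-6-methoxy-4-methylphenyl)(morpholin-4-yl)methanolate (racemic) | [Li]OC(N1CCOCC1)c1c(F)c([Li])c(C)cc1OC | intermediate
17 | 2-fluoro-3-formyl-4-methoxy-6-methylbenzoic acid | COc1cc(C)c(C(=O)O)c(F)c1C=O | intermediate
18 | 2-fluoro-3-formyl-4-methoxy-6-methylbenzoyl chloride | COc1cc(C)c(C(Cl)=O)c(F)c1C=O | intermediate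
19 | 7-(benzyloxy)-2,2,5-trimethylchroman-6-yl 2-fluoro-3-formyl-4-methoxy-6-methylbenzoate | COc1cc(C)c(C(=O)Oc2c(C)c3CCC(C)(C)Oc3cc2OCc2ccccc2)c(F)c1C=O | intermediate
20 | 7-(benzyloxy)-4-hydroxy-2,2,5-trimethylchroman-6-yl 2-fluoro-3-formyl-4-methoxy-6-methylbenzoate (racemic) | COc1cc(C)c(C(=O)Oc2c(C)c3C(O)CC(C)(C)Oc3cc2OCc2ccccc2)c(F)c1C=O | intermediate
21 | 7-(benzyloxy)-2,2,5-trimethyl-4-oxochroman-6-yl 2-fluoro-3-formyl-4-methoxy-6-methylbenzoate | COc1cc(C)c(C(=O)Oc2c(C)c3C(=O)CC(C)(C)Oc3cc2OCc2ccccc2)c(F)c1C=O | intermediate
22 | 7-hydroxy-2,2,5-trimethyl-4-oxochroman-6-yl 2-fluoro-3-formyl-4-methoxy-6-methylbenzoate | COc1cc(C)c(C(=O)Oc2c(C)c3C(=O)CC(C)(C)Oc3cc2O)c(F)c1C=O | intermediate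
23 | mollicellin B methyl ether (depsidone 24 with the ring A hydroxyl ortho to the formyl group as OCH3) | Cc1cc(OC)c(C=O)c2c1C(=O)Oc1c(cc3c(c1C)C(=O)CC(C)(C)O3)O2 | intermediate
24 | mollicellin B (depsidone of 3-formyl-4-hydroxy-6-methylbenzoic acid, carbonyl on O6 and C2 on O7 of 6,7-dihydroxy-2,2,5-trimethylchroman-4-one) | Cc1cc(O)c(C=O)c2c1C(=O)Oc1c(cc3c(c1C)C(=O)CC(C)(C)O3)O2 | target

## Step count and least certain steps

Total: 14 steps. Longest linear sequence: 10 steps (steps 1–5 and 10–14); the ring A branch (steps 6–9) joins at step 10.

**Step 3 (key step).** The likely failure is self-condensation of the quinone methide: the electron-rich arenes of 3 and 6 attack it, or it oligomerises, faster than the unactivated alkene captures it. Fallback, from 3 back to 6: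
- 3 is heated with a large excess of the far more reactive enol ether 2-methoxypropene (PhMe, sealed tube, 140 °C) to give 7-(benzyloxy)-2-methoxy-2,5-dimethylchroman F1.
- Aqueous HCl in THF opens the ketal to 4-[4-(benzyloxy)-2-hydroxy-6-methylphenyl]butan-2-one F2.
- MeMgBr (excess, THF, 0 °C) gives 5-(benzyloxy)-2-(3-hydroxy-3-methylbutyl)-3-methylphenol F3.
- TsOH (cat.) in PhMe closes the tertiary alcohol onto the phenol and returns chroman 6.

**Step 11.** The likely failure is loss of the C3 proton from the C4 cation, that is dehydrogenation to the 2H-chromene, outrunning capture by water. Fallback, from 19 back to 21: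
- The dehydrogenation is accepted: DDQ in dry benzene at reflux gives 7-(benzyloxy)-2,2,5-trimethyl-2H-chromen-6-yl 2-fluoro-3-formyl-4-methoxy-6-methylbenzoate F4.
- Mukaiyama hydration (Co(acac)2, PhSiH3, O2, i-PrOH) places the hydroxyl at benzylic C4 and gives alcohol 20, isolated in this case.
- Dess–Martin periodinane oxidises 20 to 21.

**Step 13.** The likely failures are migration of the aroyl group from O6 to the freed O7 phenoxide followed by closure from O6, or cleavage of the activated ester. Fallback: the ether is made first and the lactone last, from 9 and 17 back to 23.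
- 9 is protected (MOMCl, NaH, THF) as 7-(benzyloxy)-6-(methoxymethoxy)-2,2,5-trimethylchroman F5.
- Oxidation at C4 (DDQ, wet dioxane) gives 7-(benzyloxy)-6-(methoxymethoxy)-2,2,5-trimethylchroman-4-one F6.
- Hydrogenolysis (H2, Pd/C) gives 7-hydroxy-6-(methoxymethoxy)-2,2,5-trimethylchroman-4-one F7.
- 17 is converted with tert-butyl 2,2,2-trichloroacetimidate into tert-butyl 2-fluoro-3-formyl-4-methoxy-6-methylbenzoate F8.
- Intermolecular substitution of fluoride in F8 by F7 (K2CO3, DMF, 60 °C) gives tert-butyl 3-formyl-4-methoxy-2-{[6-(methoxymethoxy)-2,2,5-trimethyl-4-oxochroman-7-yl]oxy}-6-methylbenzoate F9.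
- TFA in CH2Cl2 removes both acid-labile groups to give 3-formyl-2-[(6-hydroxy-2,2,5-trimethyl-4-oxochroman-7-yl)oxy]-4-methoxy-6-methylbenzoic acid F10.
- Lactonisation without base (trifluoroacetic anhydride, PhMe) gives 23.

**Step 9.** The likely failures are incomplete masking of the aldehyde, so that butyllithium adds to the carbonyl, or loss of LiF from the ortho-fluoro aryllithium. Fallback, from 14 back to 17:
- 14 is converted (ethylene glycol, TsOH, PhMe, water separator) into 2-(3-bromo-2-fluoro-6-methoxy-4-methylphenyl)-1,3-dioxolane F11.
- Bromine–magnesium exchange with i-PrMgCl·LiCl (the arylmagnesium species does not eliminate fluoride) and CO2 give 3-(1,3-dioxolan-2-yl)-2-fluoro-4-methoxy-6-methylbenzoic acid F12.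
- Aqueous HCl in THF removes the acetal and returns 17.

## Further compounds

F1 | step 3 | 7-(benzyloxy)-2-methoxy-2,5-dimethylchroman (racemic) | COC1(C)CCc2c(C)cc(OCc3ccccc3)cc2O1
F2 | step 3 | 4-[4-(benzyloxy)-2-hydroxy-6-methylphenyl]butan-2-one | CC(=O)CCc1c(C)cc(OCc2ccccc2)cc1O
F3 | step 3 | 5-(benzyloxy)-2-(3-hydroxy-3-methylbutyl)-3-methylphenol | CC(C)(O)CCc1c(C)cc(OCc2ccccc2)cc1O
F4 | step 11 | 7-(benzyloxy)-2,2,5-trimethyl-2H-chromen-6-yl 2-fluoro-3-formyl-4-methoxy-6-methylbenzoate | COc1cc(C)c(C(=O)Oc2c(C)c3C=CC(C)(C)Oc3cc2OCc2ccccc2)c(F)c1C=O
F5 | step 13 | 7-(benzyloxy)-6-(methoxymethoxy)-2,2,5-trimethylchroman | COCOc1c(C)c2CCC(C)(C)Oc2cc1OCc1ccccc1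
F6 | step 13 | 7-(benzyloxy)-6-(methoxymethoxy)-2,2,5-trimethylchroman-4-one | COCOc1c(C)c2C(=O)CC(C)(C)Oc2cc1OCc1ccccc1
F7 | step 13 | 7-hydroxy-6-(methoxymethoxy)-2,2,5-trimethylchroman-4-one | COCOc1c(C)c2C(=O)CC(C)(C)Oc2cc1O
F8 | step 13 | tert-butyl 2-fluoro-3-formyl-4-methoxy-6-methylbenzoate | COc1cc(C)c(C(=O)OC(C)(C)C)c(F)c1C=O
F9 | step 13 | tert-butyl 3-formyl-4-methoxy-2-{[6-(methoxymethoxy)-2,2,5-trimethyl-4-oxochroman-7-yl]oxy}-6-methylbenzoate | COCOc1c(C)c2C(=O)CC(C)(C)Oc2cc1Oc1c(C=O)c(OC)cc(C)c1C(=O)OC(C)(C)C
F10 | step 13 | 3-formyl-2-[(6-hydroxy-2,2,5-trimethyl-4-oxochroman-7-yl)oxy]-4-methoxy-6-methylbenzoic acid | Cc1c(O)c(Oc2c(C=O)c(OC)cc(C)c2C(=O)O)cc2OC(C)(C)CC(=O)c12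
F11 | step 9 | 2-(3-bromo-2-fluoro-6-methoxy-4-methylphenyl)-1,3-dioxolane | COc1cc(C)c(Br)c(F)c1C1OCCO1
F12 | step 9 | 3-(1,3-dioxolan-2-yl)-2-fluoro-4-methoxy-6-methylbenzoic acid | COc1cc(C)c(C(=O)O)c(F)c1C1OCCO1
A1 | alternative 1 | 7-hydroxy-3-methoxy-1,9-dimethyl-11-oxo-11H-dibenzo[b,e][1,4]dioxepine-4-carbaldehyde | Cc1cc(OC)c(C=O)c2c1C(=O)Oc1c(C)cc(O)cc1O2
A2 | alternative 1 | 3-formyl-2-(3-hydroxy-5-methylphenoxy)-4-methoxy-6-methylbenzoic acid | Cc1cc(O)cc(Oc2c(C=O)c(OC)cc(C)c2C(=O)O)c1
A3 | alternative 2 | 6-(benzyloxy)-2,2,5-trimethyl-7-[(4,8,8-trimethoxybicyclo[4.2.0]octa-1,3,5-trien-2-yl)oxy]chroman-4-one | COc1cc2CC(OC)(OC)c2c(Oc2cc3OC(C)(C)CC(=O)c3c(C)c2OCc2ccccc2)c1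
A4 | alternative 2 | 3-{[6-(benzyloxy)-2,2,5-trimethyl-4-oxochroman-7-yl]oxy}-5-methoxy-2-(trimethylsilyl)phenyl trifluoromethanesulfonate | COc1cc(OS(=O)(=O)C(F)(F)F)c([Si](C)(C)C)c(Oc2cc3OC(C)(C)CC(=O)c3c(C)c2OCc2ccccc2)c1
A5 | alternative 2 | 1,1-dimethoxyethene | C=C(OC)OC
A6 | alternative 2 | mollicellin B methyl ether lacking the ring A formyl group | Cc1cc(OC)cc2c1C(=O)Oc1c(cc3c(c1C)C(=O)CC(C)(C)O3)O2
A7 | alternative 3 | methyl 2-(2,5-dihydroxy-3-methylphenoxy)-4-methoxy-6-methylbenzoate | COC(=O)c1c(C)cc(OC)cc1Oc1cc(O)cc(C)c1O
A8 | alternative 3 | methyl 2-{[4-hydroxy-3-oxo-4-(prop-1-en-2-yl)cyclobut-1-en-1-yl]oxy}-4-methoxy-6-methylbenzoate (racemic) | COC(=O)c1c(C)cc(OC)cc1OC1=CC(=O)C1(O)C(C)=C
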